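**Plan**

- Numbering: ring A C1–C6; chain C7≡C8–C9(CH3)=C10–C11=C12–C13=C14–C15=C16(CH3)–C17=C18, with C18 the γ-carbon of the lactone; ring B C1'–C6', with C7'=C8' bonded to the lactone α-carbon (Cα).
- Cuts: C17=C18 (vinylogous aldol–elimination), C8'–Cα (Stille), C9–CH3 together with C10–C11 (methylmetalation/cross-coupling), C6–C7 and C6'–C7' (Sonogashira on one enol triflate), C11=C12 (Takai) and C15=C16 (Wittig).
- Enabling feature: the methyl-branched E alkene C9=C10 sits directly on the ring A alkyne C7≡C8, with the methyl cis to C11; this is the pattern left by syn addition of methyl–metal across the terminal alkyne of a ring A–C≡C–C≡C–H diyne.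
- Forward order: no ring is formed; rings A and B both come from the enol triflate of silylated (4R,6R)-actinol and the lactone from a purchased bromofuranone. The chain is joined C6–C7, then C9–CH3/C10–C11, then (other half) C6'–C7' and C8'–Cα, and last C17=C18.
- Stereochemistry: C3 and C3' are the carbinol carbon of actinol; C5' and C6' come from a hydroxyl-directed cis epoxidation and its opening with inversion at C5'. The E alkenes come from Wittig, Takai, syn carbometalation and syn hydrostannation; the Z ylidene from thermodynamically controlled elimination.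

Key step: step 9

Remark: 3-bromofuran-2(5H)-one is taken as purchasable; the mono-silyl diyne and the terminal ring A diyne are used directly after work-up because terminal 1,3-diynes polymerise on storage. TBS = tert-butyldimethylsilyl, TES = triethylsilyl.

**Route**

Step 1
Reactants: 1 (4R,6R)-actinol
Product: 2 (4R,6R)-4-(tert-butyldimethylsilyloxy)-2,2,6-trimethylcyclohexan-1-one
Conditions: TBSCl, imidazole, DMF, rt
Reagents that add atoms: tert-butyldimethylsilyl chloride, CC(C)(C)[Si](C)(C)Cl
Why: Imidazole-promoted silyl ether formation caps the only hydroxyl so that the later enolate, organoaluminium and hydride steps meet no acidic O–H, and neither stereocentre is touched.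

Step 2
Reactants: 2 silylated actinol
Product: 4 (4R)-4-(tert-butyldimethylsilyloxy)-2,6,6-trimethylcyclohex-1-en-1-yl trifluoromethanesulfonate, via lithium enolate 3 (not isolated)
Conditions: LiN(i-Pr)2, THF, −78 °C; PhNTf2, −78 °C → rt
Reagents that add atoms: N-phenylbis(trifluoromethanesulfonimide), O=S(=O)(N(c1ccccc1)S(=O)(=O)C(F)(F)F)C(F)(F)F
Why: The ketone has a single α-hydrogen (C6–H, C2 being quaternary), so one enolate forms and its O-sulfonylation (enol triflate formation) gives the tetrasubstituted alkenyl triflate, erasing the C6 stereocentre and leaving C4 intact.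

Step 3
Reactants: 5 1,4-bis(trimethylsilyl)buta-1,3-diyne
Product: 7 buta-1,3-diyn-1-yl(trimethyl)silane, via lithium diynide 6 (not isolated)
Conditions: MeLi·LiBr (1.0 equiv), Et2O, 0 °C → rt; H2O quench; dried Et2O solution used directly
Reagents that add atoms: none
Why: Nucleophilic cleavage of one alkynyl C–Si bond by MeLi·LiBr (monodesilylation) should stop after the first silicon because the lithium diynide is deactivated towards a second attack, and protonation gives the mono-capped terminal diyne.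

Step 4
Reactants: 4 ring enol triflate; 7 mono-silyl diyne
Product: 8 tert-butyldimethyl{[(1R)-3,5,5-trimethyl-4-[4-(trimethylsilyl)buta-1,3-diyn-1-yl]cyclohex-3-en-1-yl]oxy}silane
Conditions: Pd(PPh3)4 (5 mol %), CuI (10 mol %), i-Pr2NH, DMF, degassed, rt → 40 °C
Reagents that add atoms: none
Why: Sonogashira coupling of the enol triflate with the terminal C–H of 7 forms C6–C7, and the trimethylsilyl cap ensures that only one terminus of the diyne couples.

Step 5
Reactants: 8 silyl-capped ring A diyne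
Product: 9 {[(1R)-4-(buta-1,3-diyn-1-yl)-3,5,5-trimethylcyclohex-3-en-1-yl]oxy}(tert-butyl)dimethylsilane
Conditions: K2CO3 (cat.), MeOH/THF, 0 °C; used at once
Reagents that add atoms: none
Why: Carbonate-catalysed methanolysis (protodesilylation) cleaves the alkynyl C–SiMe3 bond much faster than the secondary O–Si bond, freeing the terminal alkyne needed for carbometalation.

Step 6
Reactants: 10 (E)-4,4-dimethoxybut-2-enal; 11 ethyl 2-(triphenylphosphoranylidene)propanoate
Product: 12 ethyl (2E,4E)-6,6-dimethoxy-2-methylhexa-2,4-dienoate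
Conditions: CH2Cl2, rt
Reagents that add atoms: none
Why: Wittig olefination with the stabilised α-methyl ylide gives the E trisubstituted enoate (C15=C16) and leaves the existing E double bond and the acetal untouched.

Step 7
Reactants: 12 acetal dienoate
Product: 13 ethyl (2E,4E)-2-methyl-6-oxohexa-2,4-dienoate
Conditions: 1 M HCl, THF, 0 °C → rt
Reagents that add atoms: water, O
Why: Mild acid-catalysed acetal hydrolysis unmasks the aldehyde without touching the ester, and the E,E dienal is the thermodynamically preferred geometry.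

Step 8
Reactants: 13 aldehyde dienoate
Product: 14 ethyl (2E,4E,6E)-7-iodo-2-methylhepta-2,4,6-trienoate
Conditions: CrCl2 (6 equiv), CHI3 (2 equiv), THF, 0 °C, dark
Reagents that add atoms: iodoform, IC(I)I
Why: Takai iodoolefination (a geminal dichromium species from CHI3 and divalent chromium adds to the aldehyde and eliminates) converts the aldehyde into the E iodoalkene C11=C12 while the ester is inert.

Step 9
Reactants: 9 ring A diyne; 14 iodotrienoate
Product: 17 ethyl (2E,4E,6E,8E)-11-[(4R)-4-(tert-butyldimethylsilyloxy)-2,6,6-trimethylcyclohex-1-en-1-yl]-2,9-dimethylundeca-2,4,6,8-tetraen-10-ynoate, via alkenyldimethylalane 15 (not isolated), via alkenylzinc chloride 16 (not isolated)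
Conditions: AlMe3 (2 equiv), Cp2ZrCl2 (0.25 equiv), ClCH2CH2Cl, 0 °C → rt; volatiles removed in vacuo; THF, ZnCl2 (1 equiv), then 14, Pd(PPh3)4 (5 mol %), rt, dark
Reagents that add atoms: trimethylaluminium, C[Al](C)C
Why: Cp2ZrCl2 and AlMe3 form a methylzirconium species that adds methyl and metal syn across the terminal C9≡C10 triple bond, methyl to the internal carbon C9 and the metal (zirconium, then aluminium by exchange) to C10, giving the E alkenylalane 15 with methyl and aluminium cis. Exchange with ZnCl2 gives 16, and zerovalent palladium couples it with 14 by oxidative addition into the C11–I bond, transmetalation and reductive elimination, each with retention, so C10–C11 forms with the C9=C10 and C11=C12 geometries intact. The closest known reaction type is zirconium-catalysed methylalumination of terminal alkynes, enynes and conjugated diynes followed by palladium/zinc cross-coupling of the alkenylalane (Negishi coupling). No ring is closed and no stereocentre is created; the only stereochemical element, the C9=C10 geometry, is fixed by the syn addition. The step needs site selectivity for the terminal over the internal alkyne and methyl delivery to C9: the C7≡C8 alkyne is buried between the C1 gem-dimethyl and C5 methyl groups of the tetrasubstituted ring alkene, and the unsubstituted terminus takes the metal for steric reasons. The silyl ether keeps the hydroxyl from consuming AlMe3, and the ester of 14 is inert to the alkenylzinc.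

Step 10
Reactants: 17 polyenynoate ester
Product: 18 (2E,4E,6E,8E)-11-[(4R)-4-(tert-butyldimethylsilyloxy)-2,6,6-trimethylcyclohex-1-en-1-yl]-2,9-dimethylundeca-2,4,6,8-tetraen-10-yn-1-ol
Conditions: i-Bu2AlH (2.5 equiv), CH2Cl2, −78 °C; aq. potassium sodium tartrate work-up
Reagents that add atoms: none
Why: Hydride reduction of the conjugated ester in 1,2-fashion at low temperature gives the allylic alcohol, and the alkyne, polyene and silyl ether are inert.

Step 11
Reactants: 18 polyenynol
Product: 19 (2E,4E,6E,8E)-11-[(4R)-4-(tert-butyldimethylsilyloxy)-2,6,6-trimethylcyclohex-1-en-1-yl]-2,9-dimethylundeca-2,4,6,8-tetraen-10-ynal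
Conditions: MnO2 (excess), CH2Cl2, rt, dark
Reagents that add atoms: none
Why: MnO2 oxidises the allylic alcohol selectively to the conjugated aldehyde (allylic oxidation) under neutral conditions that should neither over-oxidise nor isomerise the polyene.

Step 12
Reactants: 4 ring enol triflate; 20 ethynyl(trimethyl)silane
Product: 21 tert-butyldimethyl{[(1R)-3,5,5-trimethyl-4-[(trimethylsilyl)ethynyl]cyclohex-3-en-1-yl]oxy}silane
Conditions: Pd(PPh3)4 (5 mol %), CuI (10 mol %), i-Pr2NH, DMF, rt → 50 °C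
Reagents that add atoms: none
Why: Sonogashira coupling of the same enol triflate with the terminal alkyne forms the C6'–C7' bond of ring B.

Step 13
Reactants: 21 ring B silyl enyne
Product: 22 (1R)-4-ethynyl-3,5,5-trimethylcyclohex-3-en-1-ol
Conditions: Bu4NF (2.5 equiv), THF, 0 °C → rt
Reagents that add atoms: none
Why: Fluoride cleaves both the alkynyl C–Si and the O–Si bond (desilylation), liberating the terminal alkyne and the C3' hydroxyl that is needed to steer the epoxidation.

Step 14
Reactants: 22 enynol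
Product: 23 (1S,3S,6S)-6-ethynyl-1,5,5-trimethyl-7-oxabicyclo[4.1.0]heptan-3-ol (oxirane cis to the hydroxyl)
Conditions: VO(acac)2 (5 mol %), t-BuOOH (1.5 equiv), toluene, 0 °C → rt
Reagents that add atoms: tert-butyl hydroperoxide, CC(C)(C)OO
Why: In this hydroxyl-directed epoxidation the vanadium alkoxide of the homoallylic C3' hydroxyl delivers the peroxide oxygen to the face of the tetrasubstituted C5'=C6' alkene that carries the hydroxyl, so both new stereocentres are set with the oxirane cis to the C3' oxygen, and the alkyne is inert.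

Step 15
Reactants: 23 cis-epoxy alcohol
Product: 24 (1S,2R,4S)-1-ethynyl-2,6,6-trimethylcyclohexane-1,2,4-triol
Conditions: HClO4 (5 % aq.), THF/H2O, 0 °C → rt
Reagents that add atoms: water, O
Why: Acid-catalysed epoxide hydrolysis with trans-diaxial opening (Fürst–Plattner rule) should place water on C5' anti to the oxirane oxygen, because C6' is neopentyl-like and carries the inductively withdrawing ethynyl group and because opening at C5' leads directly to the chair with an equatorial C3' hydroxyl; C5' is thus inverted, C6' keeps its oxygen, and the trans 5',6'-diol has its C6' hydroxyl cis to the C3' hydroxyl.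

Step 16
Reactants: 24 triol alkyne
Product: 25 (1S,2R,4S)-1-ethynyl-2,6,6-trimethyl-1,2,4-tris(triethylsilyloxy)cyclohexane
Conditions: Et3SiOTf (4.5 equiv), 2,6-lutidine, CH2Cl2, −40 °C → rt
Reagents that add atoms: triethylsilyl trifluoromethanesulfonate, CC[Si](CC)(CC)OS(=O)(=O)C(F)(F)F
Why: Silyl triflate with 2,6-lutidine silylates the secondary and both hindered tertiary hydroxyls (silyl ether formation), which keeps them from consuming silyl triflate or ionising in the butenolide steps.

Step 17
Reactants: 25 tris-silyl alkyne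
Product: 26 tributyl[(E)-2-[(1R,2R,4S)-2,6,6-trimethyl-1,2,4-tris(triethylsilyloxy)cyclohexyl]ethenyl]stannane
Conditions: Bu3SnH (1.3 equiv, slow addition), PdCl2(PPh3)2 (3 mol %), THF, 0 °C → rt
Reagents that add atoms: tributyltin hydride, CCCC[SnH](CCCC)CCCC
Why: Palladium-catalysed hydrostannation adds Sn–H syn across the terminal alkyne with tin at the unhindered terminal carbon, the fully substituted propargylic carbon C6' enforcing this regiochemistry, which gives the E alkenylstannane C7'=C8'.

Step 18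
Reactants: 26 alkenylstannane; 27 3-bromofuran-2(5H)-one
Product: 28 3-[(E)-2-[(1R,2R,4S)-2,6,6-trimethyl-1,2,4-tris(triethylsilyloxy)cyclohexyl]ethenyl]furan-2(5H)-one
Conditions: Pd2(dba)3 (2.5 mol %), AsPh3 (20 mol %), DMF, rt → 45 °C
Reagents that add atoms: none
Why: Stille coupling of the E alkenylstannane with the α-bromobutenolide forms C8'–Cα with retention of alkene geometry under base-free conditions that spare the acidic γ-methylene of the lactone and the silyl ethers.

Step 19
Reactants: 28 ring B butenolide; 19 polyenynal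
Product: 31 tetrasilyl ether of the target (ring A O-TBS; ring B tris-O-TES; 5Z), via silyloxyfuran 29 (not isolated), via aldol silyl ether 30 (not isolated)
Conditions: 28, t-BuMe2SiOTf (1.3 equiv), i-Pr2NEt (3 equiv), CH2Cl2, 0 °C; 19, −78 → −20 °C; DBU (3 equiv), −20 °C → rt, dark
Reagents that add atoms: none
Why: Soft enolisation turns the butenolide into the 2-silyloxyfuran 29, whose γ-carbon adds to the silyl-activated aldehyde in a vinylogous Mukaiyama aldol reaction, and DBU then removes the γ-proton of 30 and expels silanolate (E1cB elimination) to give the conjugated C17=C18 double bond, the Z isomer being favoured thermodynamically because the chain lies on the side of the ring oxygen and away from the lactone β-hydrogen.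

Step 20
Reactants: 31 tetrasilyl ether
Product: 32 CNP0163979.1
Conditions: HF·pyridine, pyridine, THF, 0 °C → rt, dark
Reagents that add atoms: none
Why: Buffered HF·pyridine cleaves the secondary TBS ether and the three TES ethers (fluoride desilylation) without the base that would open the ylidenebutenolide or the strong acid that would ionise the tertiary allylic C6' alcohol, and no stereocentre is affected.

**Compound list**

1 | (4R,6R)-4-hydroxy-2,2,6-trimethylcyclohexan-1-one ((4R,6R)-actinol) | C[C@H]1C(=O)C(C)(C)C[C@H](O)C1 | starting material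
2 | (4R,6R)-4-(tert-butyldimethylsilyloxy)-2,2,6-trimethylcyclohexan-1-one | C[C@H]1C(=O)C(C)(C)C[C@H](O[Si](C)(C)C(C)(C)C)C1 | intermediate
3 | lithium (4R)-4-(tert-butyldimethylsilyloxy)-2,6,6-trimethylcyclohex-1-en-1-olate (formed in situ) | CC1=C(O[Li])C(C)(C)C[C@H](O[Si](C)(C)C(C)(C)C)C1 | intermediate
4 | (4R)-4-(tert-butyldimethylsilyloxy)-2,6,6-trimethylcyclohex-1-en-1-yl trifluoromethanesulfonate | CC1=C(OS(=O)(=O)C(F)(F)F)C(C)(C)C[C@H](O[Si](C)(C)C(C)(C)C)C1 | intermediate
5 | 1,4-bis(trimethylsilyl)buta-1,3-diyne | C[Si](C)(C)C#CC#C[Si](C)(C)C | starting material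
6 | lithium 4-(trimethylsilyl)buta-1,3-diyn-1-ide (formed in situ) | [Li]C#CC#C[Si](C)(C)C | intermediate
7 | buta-1,3-diyn-1-yl(trimethyl)silane | C#CC#C[Si](C)(C)C | intermediate
8 | tert-butyldimethyl{[(1R)-3,5,5-trimethyl-4-[4-(trimethylsilyl)buta-1,3-diyn-1-yl]cyclohex-3-en-1-yl]oxy}silane | CC1=C(C#CC#C[Si](C)(C)C)C(C)(C)C[C@H](O[Si](C)(C)C(C)(C)C)C1 | intermediate
9 | {[(1R)-4-(buta-1,3-diyn-1-yl)-3,5,5-trimethylcyclohex-3-en-1-yl]oxy}(tert-butyl)dimethylsilane | CC1=C(C#CC#C)C(C)(C)C[C@H](O[Si](C)(C)C(C)(C)C)C1 | intermediate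
10 | (E)-4,4-dimethoxybut-2-enal | COC(OC)/C=C/C=O | starting material
11 | ethyl 2-(triphenylphosphoranylidene)propanoate | CCOC(=O)C(C)=P(c1ccccc1)(c1ccccc1)c1ccccc1 | starting material
12 | ethyl (2E,4E)-6,6-dimethoxy-2-methylhexa-2,4-dienoate | CCOC(=O)/C(C)=C/C=C/C(OC)OC | intermediate
13 | ethyl (2E,4E)-2-methyl-6-oxohexa-2,4-dienoate | CCOC(=O)/C(C)=C/C=C/C=O | intermediate
14 | ethyl (2E,4E,6E)-7-iodo-2-methylhepta-2,4,6-trienoate | CCOC(=O)/C(C)=C/C=C/C=C/I | intermediate
15 | [(1E)-4-[(4R)-4-(tert-butyldimethylsilyloxy)-2,6,6-trimethylcyclohex-1-en-1-yl]-2-methylbut-1-en-3-yn-1-yl]dimethylalane (formed in situ) | CC1=C(C#C/C(C)=C/[Al](C)C)C(C)(C)C[C@H](O[Si](C)(C)C(C)(C)C)C1 | intermediate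
16 | chloro[(1E)-4-[(4R)-4-(tert-butyldimethylsilyloxy)-2,6,6-trimethylcyclohex-1-en-1-yl]-2-methylbut-1-en-3-yn-1-yl]zinc (formed in situ) | CC1=C(C#C/C(C)=C/[Zn]Cl)C(C)(C)C[C@H](O[Si](C)(C)C(C)(C)C)C1 | intermediate
17 | ethyl (2E,4E,6E,8E)-11-[(4R)-4-(tert-butyldimethylsilyloxy)-2,6,6-trimethylcyclohex-1-en-1-yl]-2,9-dimethylundeca-2,4,6,8-tetraen-10-ynoate | CC1=C(C#C/C(C)=C/C=C/C=C/C=C(C)/C(=O)OCC)C(C)(C)C[C@H](O[Si](C)(C)C(C)(C)C)C1 | intermediate
18 | (2E,4E,6E,8E)-11-[(4R)-4-(tert-butyldimethylsilyloxy)-2,6,6-trimethylcyclohex-1-en-1-yl]-2,9-dimethylundeca-2,4,6,8-tetraen-10-yn-1-ol | CC1=C(C#C/C(C)=C/C=C/C=C/C=C(C)/CO)C(C)(C)C[C@H](O[Si](C)(C)C(C)(C)C)C1 | intermediate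
19 | (2E,4E,6E,8E)-11-[(4R)-4-(tert-butyldimethylsilyloxy)-2,6,6-trimethylcyclohex-1-en-1-yl]-2,9-dimethylundeca-2,4,6,8-tetraen-10-ynal | CC1=C(C#C/C(C)=C/C=C/C=C/C=C(C)/C=O)C(C)(C)C[C@H](O[Si](C)(C)C(C)(C)C)C1 | intermediate
20 | ethynyl(trimethyl)silane | C#C[Si](C)(C)C | starting material
21 | tert-butyldimethyl{[(1R)-3,5,5-trimethyl-4-[(trimethylsilyl)ethynyl]cyclohex-3-en-1-yl]oxy}silane | CC1=C(C#C[Si](C)(C)C)C(C)(C)C[C@H](O[Si](C)(C)C(C)(C)C)C1 | intermediate
22 | (1R)-4-ethynyl-3,5,5-trimethylcyclohex-3-en-1-ol | CC1=C(C#C)C(C)(C)C[C@H](O)C1 | intermediate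
23 | (1S,3S,6S)-6-ethynyl-1,5,5-trimethyl-7-oxabicyclo[4.1.0]heptan-3-ol (oxirane cis to the hydroxyl) | C#C[C@]12O[C@@]1(C)C[C@@H](O)CC2(C)C | intermediate
24 | (1S,2R,4S)-1-ethynyl-2,6,6-trimethylcyclohexane-1,2,4-triol (C1 hydroxyl cis to C4 hydroxyl, trans to C2 hydroxyl) | C#C[C@@]1(O)C(C)(C)C[C@H](O)C[C@@]1(C)O | intermediate
25 | (1S,2R,4S)-1-ethynyl-2,6,6-trimethyl-1,2,4-tris(triethylsilyloxy)cyclohexane | C#C[C@@]1(O[Si](CC)(CC)CC)C(C)(C)C[C@H](O[Si](CC)(CC)CC)C[C@@]1(C)O[Si](CC)(CC)CC | intermediate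
26 | tributyl[(E)-2-[(1R,2R,4S)-2,6,6-trimethyl-1,2,4-tris(triethylsilyloxy)cyclohexyl]ethenyl]stannane | CCCC[Sn](CCCC)(CCCC)/C=C/[C@@]1(O[Si](CC)(CC)CC)C(C)(C)C[C@H](O[Si](CC)(CC)CC)C[C@@]1(C)O[Si](CC)(CC)CC | intermediate
27 | 3-bromofuran-2(5H)-one | O=C1OCC=C1Br | starting material
28 | 3-[(E)-2-[(1R,2R,4S)-2,6,6-trimethyl-1,2,4-tris(triethylsilyloxy)cyclohexyl]ethenyl]furan-2(5H)-one | O=C1OCC=C1/C=C/[C@@]1(O[Si](CC)(CC)CC)C(C)(C)C[C@H](O[Si](CC)(CC)CC)C[C@@]1(C)O[Si](CC)(CC)CC | intermediate
29 | 2-(tert-butyldimethylsilyloxy)-3-[(E)-2-[(1R,2R,4S)-2,6,6-trimethyl-1,2,4-tris(triethylsilyloxy)cyclohexyl]ethenyl]furan (formed in situ) | CC(C)(C)[Si](C)(C)Oc1occc1/C=C/[C@@]1(O[Si](CC)(CC)CC)C(C)(C)C[C@H](O[Si](CC)(CC)CC)C[C@@]1(C)O[Si](CC)(CC)CC | intermediate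
30 | aldol silyl ether: 5-[1-(tert-butyldimethylsilyloxy)-polyenynyl]furan-2(5H)-one from 29 and 19, mixture of diastereomers at the two new sp3 carbons (formed in situ) | CC1=C(C#C/C(C)=C/C=C/C=C/C=C(C)/C(O[Si](C)(C)C(C)(C)C)C2C=C(/C=C/[C@@]3(O[Si](CC)(CC)CC)C(C)(C)C[C@H](O[Si](CC)(CC)CC)C[C@@]3(C)O[Si](CC)(CC)CC)C(=O)O2)C(C)(C)C[C@H](O[Si](C)(C)C(C)(C)C)C1 | intermediate
31 | tetrasilyl ether of the target: ring A 3-O-TBS, ring B 3',5',6'-tris-O-TES, (5Z)-ylidenebutenolide | CC1=C(C#C/C(C)=C/C=C/C=C/C=C(C)/C=C2C=C(/C=C/[C@@]3(O[Si](CC)(CC)CC)C(C)(C)C[C@H](O[Si](CC)(CC)CC)C[C@@]3(C)O[Si](CC)(CC)CC)C(=O)O/2)C(C)(C)C[C@H](O[Si](C)(C)C(C)(C)C)C1 | intermediate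
32 | CNP0163979.1: (5Z)-5-[(2E,4E,6E,8E)-11-[(4R)-4-hydroxy-2,6,6-trimethylcyclohex-1-en-1-yl]-2,9-dimethylundeca-2,4,6,8-tetraen-10-yn-1-ylidene]-3-[(E)-2-[(1R,2R,4S)-1,2,4-trihydroxy-2,6,6-trimethylcyclohexyl]ethenyl]furan-2(5H)-one | CC1=C(C#C/C(C)=C/C=C/C=C/C=C(C)/C=C2C=C(/C=C/[C@@]3(O)C(C)(C)C[C@H](O)C[C@@]3(C)O)C(=O)O/2)C(C)(C)C[C@H](O)C1 | target

**Step count and risks**

Total: 20 steps. Longest linear sequence: 11 steps (steps 1, 2, 12–20, from actinol through ring B to the target).

Steps most likely to fail: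

1. Step 9. The acidic C–H of the conjugated diyne may be aluminated instead of carbometalated, carbometalation may be incomplete or occur twice, and the polyene may partly isomerise during the coupling. Fallback: the C9 methyl and the C9=C10 geometry are bought instead of made. Setting out from triflate 4, Sonogashira coupling with purchased (E)-3-methylpent-2-en-4-yn-1-ol (Pd(PPh3)4, CuI, i-Pr2NH) would give the ring A enynol F1; CBr4/PPh3 would give the allylic bromide F2, and PPh3 in toluene the phosphonium bromide F3. Wittig olefination of F3 with aldehyde 13 (NaOMe, CH2Cl2/MeOH), followed by iodine-catalysed equilibration of the new C11=C12 bond to E, would rejoin the route at ester 17.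

2. Step 15. Water may open the oxirane at the propargylic carbon C6', or a cation-driven 1,2-shift may compete with clean inversion at C5'. Fallback: a carbonyl group on C6' forces opening at C5'. Setting out from triflate 4, palladium-catalysed methoxycarbonylation (Pd(OAc)2, dppp, CO, MeOH, Et3N, DMF) would give the ring methyl ester F4, and i-Bu2AlH the allylic alcohol F5. Sharpless epoxidation (Ti(Oi-Pr)4, diethyl tartrate, t-BuOOH; tartrate enantiomer chosen so that the oxirane forms cis to the silyloxy group) would give the epoxy alcohol F6, and Dess–Martin oxidation the epoxy aldehyde F7. Aqueous HClO4 in THF should open F7 only at C5', the carbon remote from the formyl group, with inversion and loss of the silyl ether, giving the trihydroxy aldehyde F8. Persilylation (Et3SiOTf, 2,6-lutidine) to the tris(triethylsilyl) aldehyde F9 and Ohira–Bestmann alkynylation (dimethyl (1-diazo-2-oxopropyl)phosphonate, K2CO3, MeOH) would return to the route at 25.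

3. Step 19. The silyl triflate may ionise the tertiary allylic C6'–O bond, which is conjugated to the electron-rich silyloxyfuran, and the elimination may not be fully Z-selective. Fallback: the lactone is attached to the polyene before ring B, so ring B never meets silyl triflate. Setting out from bromofuranone 27 and aldehyde 19, t-BuMe2SiOTf/i-Pr2NEt would give 3-bromo-2-(tert-butyldimethylsilyloxy)furan F10, which should add to 19 to give the bromo aldol silyl ether F11; DBU would then give the (Z)-3-bromo-5-ylidenebutenolide F12. Stille coupling of F12 with stannane 26 (Pd2(dba)3, AsPh3, DMF, rt) would rejoin the route at 31.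

Further compounds
F1 | step 9 | (2E)-5-[(4R)-4-(tert-butyldimethylsilyloxy)-2,6,6-trimethylcyclohex-1-en-1-yl]-3-methylpent-2-en-4-yn-1-ol | CC1=C(C#C/C(C)=C/CO)C(C)(C)C[C@H](O[Si](C)(C)C(C)(C)C)C1
F2 | step 9 | {[(1R)-4-[(3E)-5-bromo-3-methylpent-3-en-1-yn-1-yl]-3,5,5-trimethylcyclohex-3-en-1-yl]oxy}(tert-butyl)dimethylsilane | CC1=C(C#C/C(C)=C/CBr)C(C)(C)C[C@H](O[Si](C)(C)C(C)(C)C)C1
F3 | step 9 | [(2E)-5-[(4R)-4-(tert-butyldimethylsilyloxy)-2,6,6-trimethylcyclohex-1-en-1-yl]-3-methylpent-2-en-4-yn-1-yl]triphenylphosphonium bromide | CC1=C(C#C/C(C)=C/C[P+](c2ccccc2)(c2ccccc2)c2ccccc2)C(C)(C)C[C@H](O[Si](C)(C)C(C)(C)C)C1.[Br-]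
F4 | step 15 | methyl (4R)-4-(tert-butyldimethylsilyloxy)-2,6,6-trimethylcyclohex-1-ene-1-carboxylate | CC1=C(C(=O)OC)C(C)(C)C[C@H](O[Si](C)(C)C(C)(C)C)C1
F5 | step 15 | [(4R)-4-(tert-butyldimethylsilyloxy)-2,6,6-trimethylcyclohex-1-en-1-yl]methanol | CC1=C(CO)C(C)(C)C[C@H](O[Si](C)(C)C(C)(C)C)C1
F6 | step 15 | [3-(tert-butyldimethylsilyloxy)-1,5,5-trimethyl-7-oxabicyclo[4.1.0]heptan-6-yl]methanol, oxirane cis to the silyloxy group | OC[C@]12O[C@@]1(C)C[C@@H](O[Si](C)(C)C(C)(C)C)CC2(C)C
F7 | step 15 | 3-(tert-butyldimethylsilyloxy)-1,5,5-trimethyl-7-oxabicyclo[4.1.0]heptane-6-carbaldehyde, oxirane cis to the silyloxy group | O=C[C@]12O[C@@]1(C)C[C@@H](O[Si](C)(C)C(C)(C)C)CC2(C)C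
F8 | step 15 | 1,2,4-trihydroxy-2,6,6-trimethylcyclohexane-1-carbaldehyde, C1 hydroxyl cis to C4 hydroxyl and trans to C2 hydroxyl | O=C[C@@]1(O)C(C)(C)C[C@H](O)C[C@@]1(C)O
F9 | step 15 | 2,6,6-trimethyl-1,2,4-tris(triethylsilyloxy)cyclohexane-1-carbaldehyde, same configuration as F8 | O=C[C@@]1(O[Si](CC)(CC)CC)C(C)(C)C[C@H](O[Si](CC)(CC)CC)C[C@@]1(C)O[Si](CC)(CC)CC
F10 | step 19 | 3-bromo-2-(tert-butyldimethylsilyloxy)furan | CC(C)(C)[Si](C)(C)Oc1occc1Br
F11 | step 19 | 3-bromo-5-[1-(tert-butyldimethylsilyloxy)-polyenynyl]furan-2(5H)-one from F10 and 19, mixture of diastereomers | CC1=C(C#C/C(C)=C/C=C/C=C/C=C(C)/C(O[Si](C)(C)C(C)(C)C)C2C=C(Br)C(=O)O2)C(C)(C)C[C@H](O[Si](C)(C)C(C)(C)C)C1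
F12 | step 19 | (5Z)-3-bromo-5-[(2E,4E,6E,8E)-11-[(4R)-4-(tert-butyldimethylsilyloxy)-2,6,6-trimethylcyclohex-1-en-1-yl]-2,9-dimethylundeca-2,4,6,8-tetraen-10-yn-1-ylidene]furan-2(5H)-one | CC1=C(C#C/C(C)=C/C=C/C=C/C=C(C)/C=C2C=C(Br)C(=O)O/2)C(C)(C)C[C@H](O[Si](C)(C)C(C)(C)C)C1
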